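## Analysis of the target

- The target is a guaian-6,12-olide: a cis-fused hydroazulene (cyclopentane C1–C5, cycloheptane C1, C5–C10) with a trans-fused α-methylene-γ-butyrolactone on C6/C7 (C11–C13).
- An oxygen links C4 to C14, and C14 is doubly bonded to C10. The atoms O, C4, C5, C1, C10 and C14 therefore form a dihydropyran bridged across the cyclopentane (a 2-oxabicyclo[3.2.1]octene). C4 also carries the free hydroxymethyl C15, C8 an (R)-2-methylbutanoate and C9 an acetate.
- There are seven ring stereocentres (C1, C4, C5, C6, C7, C8, C9) and one in the acyl group. Taking α as the face of H-1 and H-5: the C4 oxygen is β (4S), the lactone oxygen on C6 is α, C11 on C7 is β, the C8 ester is β and the C9 acetate is α.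
- Sensitive groups are the α-methylene lactone (Michael acceptor), the C10=C14 enol ether with its allylic C9 acetate (glycal-like, ionizes with acid with allylic transposition), and two different esters on vicinal carbons (acyl migration). The end game must therefore be buffered and the last deprotection non-acidic.
- The difficulties are the quaternary ether carbon C4 next to the ring fusion, and four contiguous cycloheptane centres in an α,β,β,α pattern. H-6 and H-9 sit on the β face, which is covered by the O4–C14 bridge, so neither can be set by a hydride arriving from outside. The oxygen functions at C6 and C9 must also be told apart.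
- The strategy rests on this feature: C6 and C9 are oxygenated and 1,4-related through C7–C8, C10 carries the one-carbon unit C14, and the bonds C1–C10 and C5–C6 lie on the face of the C4 oxygen. This is a 2-substituted cyclopentane-1,3-dione (C9, C10, C6, C7, C8) expanded by C1 and C5 of a cyclopentene whose allylic tertiary oxygen steers both new bonds.

## Retrosynthetic reasoning

**Esters and C8/C9 (37 back to 29).** The target 37 is the desilylated form of 36; the C15 silyl ether is removed last because every earlier step needs O15 masked. 36 comes from 34 by esterification with acid 35, and 34 from diol 33 by acetylation of the less hindered allylic 9-hydroxyl. The C9–H bond of 33 is cut back to ketone 32: the hydrogen must arrive on the shielded β face, so it is delivered from boron bound to the 8β-hydroxyl. That 8β-hydroxyl is contra-steric (cis to C11), so 32 is traced to the 8α-alcohol 30 by inversion, and 30 to ketone 29 by enolate hydroxylation on the open α face.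

**Lactone (29 back to 20).** The exocyclic methylene of 29 is cut to the phenylsulfanylmethyl lactone 27 (sulfoxide elimination), which avoids any lactone enolate next to the more acidic C9 ketone. The C6–O bond of 27 is cut with inversion to mesylate 25, from alcohol 24 and ketone 23: an external hydride can only give the 6β-alcohol, so the lactone oxygen is brought in by SN2 from the α face. The C11–C13 bond of 23 is cut to alkylidene 22 (conjugate addition of a phenylsulfanylmethyl group, α-protonation of C7), and the C7–C11 bond of 22 to the C6 ketone 20 (aldol condensation with a two-carbon glyoxylate unit).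

**Pyran (20 back to 16).** The C10=C14 double bond of 20 is cut to the O,S-acetal 18 (sulfoxide elimination), and the O4–C14 bond of 18 to sulfoxide 17 and sulfide 16 (Pummerer closure). The phenylsulfanyl group thus raises C14 to the aldehyde oxidation level exactly where the tertiary alcohol can trap it.

**Key disconnection (16 back to 13).** In 16 the bonds C1–C10 and C5–C6 are cut and C6–C10 is re-formed. This returns the symmetric dione ring and the cyclopentene, joined through a formaldehyde acetal between the enol oxygen and the C4 oxygen in 13. It is chosen because one operation builds the seven-membered ring, both ring-fusion centres and the 1,4-dioxygenation, and frees the C4 hydroxyl needed next. The silyl group is tert-butyldiphenylsilyl rather than tert-butyldimethylsilyl, because it must survive aqueous HCl and trifluoroacetic acid.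

**Acetal (13 back to 8 and 11).** The enol carbon–oxygen bond of 13 is cut to dione 11 and the chloromethyl ether 12, made from the methylthiomethyl ether 8. Dione 11 is the three-component product of 9, thiophenol 10 and the one-carbon unit that becomes C14.

**Tertiary allylic alcohol (8 back to 1).** 8 comes from alcohol 7. Its carbinol centre (the later C4) is set by Sharpless epoxidation of 2 (from ester 1) to 3, silylation to 4, and selenide opening/selenoxide elimination, which moves the alkene without touching that centre.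

## Alternatives that were turned down

**Alternative 1:** gold-catalysed enyne cyclization with carboxylate capture.
- Disconnection: C4–C5 and O–C6, leading back to the cycloheptene enyne acid A2.
- Forward step: Ph3PAuNTf2 (monovalent gold) activates the terminal alkyne of A2, the ring alkene attacks in 5-exo-dig fashion, and the acid traps C6 anti to the new bond, giving the 4(15)-methylene lactone A1.
- For it: cyclopentane and lactone form together, and the C6 oxygen is placed by anti addition without any ketone reduction. On this point it is stronger than the chosen route, which needs a reduction and an inverting lactonization.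
- Against it: A2 must already carry C1, C7, C8, C9 and C10 as defined centres on a seven-membered ring, which is a long asymmetric synthesis before the key step. A1 still lacks the C4 oxygen, so the quaternary centre, the O4–C14 bridge and the strained enol ether would all have to be made late on a flexible bicycle by reagent control, with three orthogonal protecting groups.
- Comparison: the chosen strategy sets C4 first, by a catalytic enantioselective step, and uses it to control C1 and C5.

**Alternative 2:** transannular oxa-Diels–Alder reaction of a germacranolide enal.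
- Disconnection: C1–C5 and O–C4, leading back to the ten-membered dienal A4.
- Forward step: on heating or with Me2AlCl, the enal (O=C14–C10=C1) adds across C4=C5, giving the silyl ether A3, one deprotection from the target.
- For it: cyclopentane, cycloheptane and dihydropyran appear in one step with no later functionalization. In end-game step economy it is clearly stronger than the chosen route.
- Against it: the problem moves into A4, an (E,E)-cyclodecadiene that already holds the α-methylene lactone, both esters and four contiguous centres. Such rings are hard to close, undergo Cope rearrangement when heated, and need not react through the conformer that gives 4β-O with 1α,5α-H. The Lewis acid would meet a product with an ionizable allylic acetate.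
- Comparison: all the risk falls on the last step and the most valuable material. The chosen strategy accepts a longer end game but puts its risky step eighth, on a precursor made from commodity chemicals.

**Alternative 3:** intramolecular nitrile oxide cycloaddition onto the cyclopentene.
- Disconnection: C5–C6 and O–C4 (as an isoxazoline), leading back to aldoxime A6.
- Forward step: NaOCl converts A6 into the nitrile oxide, which adds across the trisubstituted C4=C5 alkene to give the isoxazoline-bridged hydroazulene A5.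
- For it: the C4 oxygen and C5 are set suprafacially in one step, and N–O cleavage would reveal the same C4-hydroxy/C6-keto pattern as compound 16 with C7–C10 already substituted. C8 and C9 would come from acyclic stereocontrol, where the chosen route relies on late substrate control, so on this point it is as strong or stronger.
- Against it: closing a seven-membered ring by this cycloaddition is slow and competes with nitrile oxide dimerization. The facial selectivity relative to C1 is not enforced by a short tether. A6 needs five defined centres and four different protecting groups. After N–O cleavage, the retro-aldol-prone β-hydroxy ketone, the C6 reduction problem and the enol ether closure all remain.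
- Comparison: the chosen route reaches its key step in seven steps from achiral materials with a single catalytic asymmetric step, and its tether enforces the facial selectivity that A6 leaves open.

Key step: step 8

Remark on conventions: guaiane numbering is used throughout; α is the face of H-1 and H-5, β the face of the C4 oxygen; TBDPS = tert-butyldiphenylsilyl; the skeleton of 16–20 is an 11,12,13-trinorguaiane.

Remark on undefined centres: centres that are destroyed later (C10 in 16–19, C14 in 18–19, C11 in 21 and 23–28, sulfur and selenium) and the alkene geometry of 22 are left undefined and are expected to be mixtures.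

## Route

Step 1
Reactants: 1 methyl cyclopent-1-ene-1-carboxylate
Product: 2 cyclopent-1-en-1-ylmethanol
Conditions: i-Bu2AlH (2.2 equiv), CH2Cl2, −78 °C
Reagents that add atoms: none
Why: 1,2-Reduction of a conjugated ester with i-Bu2AlH gives the allylic alcohol and leaves the ring alkene intact.

Step 2
Reactants: 2 cyclopent-1-en-1-ylmethanol
Product: 3 [(1R,5R)-6-oxabicyclo[3.1.0]hexan-1-yl]methanol
Conditions: Ti(OiPr)4 (10 mol %), diisopropyl (2S,3S)-tartrate (12 mol %), t-BuOOH, 4 Å molecular sieves, CH2Cl2, −20 °C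
Reagents that add atoms: tert-butyl hydroperoxide, CC(C)(C)OO
Why: Sharpless asymmetric epoxidation of a trisubstituted allylic alcohol; the (2S,3S)-tartrate, which turns (E)-hex-2-en-1-ol into its (2R,3R)-epoxide, should deliver oxygen to the face that makes the fully substituted carbon R, the later C4 of the target.

Step 3
Reactants: 3 [(1R,5R)-6-oxabicyclo[3.1.0]hexan-1-yl]methanol
Product: 4 tert-butyl{[(1R,5R)-6-oxabicyclo[3.1.0]hexan-1-yl]methoxy}diphenylsilane
Conditions: TBDPSCl, imidazole, CH2Cl2, 0 °C → rt
Reagents that add atoms: tert-butyl(chloro)diphenylsilane, CC(C)(C)[Si](Cl)(c1ccccc1)c1ccccc1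
Why: Silylation of the primary alcohol; doing it before the epoxide opening excludes Payne rearrangement, and the diphenylsilyl ether later survives aqueous HCl and trifluoroacetic acid.

Step 4
Reactants: 4 tert-butyl{[(1R,5R)-6-oxabicyclo[3.1.0]hexan-1-yl]methoxy}diphenylsilane
Product: 7 (1S)-1-[(tert-butyldiphenylsilyloxy)methyl]cyclopent-2-en-1-ol, via hydroxy selenide 5 (not isolated), via selenoxide 6 (not isolated)
Conditions: PhSeSePh, NaBH4, EtOH, 0 °C → reflux; then H2O2 (30 %), THF, 0 °C → rt
Reagents that add atoms: none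
Why: Phenylselenolate opens the epoxide at the secondary carbon with inversion (SN2), and the selenoxide then undergoes syn-elimination, which can only go away from the fully substituted carbinol carbon. The carbinol centre is untouched; its descriptor changes from R to S only because the ligand priorities change.

Step 5
Reactants: 7 (1S)-1-[(tert-butyldiphenylsilyloxy)methyl]cyclopent-2-en-1-ol
Product: 8 tert-butyl{[(1S)-1-(methylsulfanylmethoxy)cyclopent-2-en-1-yl]methoxy}diphenylsilane
Conditions: DMSO, Ac2O, AcOH, rt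
Reagents that add atoms: dimethyl sulfoxide, CS(C)=O
Why: Pummerer-type methylthiomethylation with DMSO/Ac2O etherifies tertiary alcohols without base, so neither silyl migration nor ionization of the allylic carbinol is expected.

Step 6
Reactants: 9 cyclopentane-1,3-dione; 10 thiophenol
Product: 11 2-(phenylsulfanylmethyl)cyclopentane-1,3-dione
Conditions: aq. formaldehyde (37 %), Et3N (cat.), EtOH, rt
Reagents that add atoms: formaldehyde, C=O
Why: Knoevenagel condensation with formaldehyde and conjugate addition of the thiol to the transient 2-methylene dione is a known three-component route to 2-(arylsulfanylmethyl)-1,3-diones; the thiol traps the methylene dione before it dimerizes.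

Step 7
Reactants: 8 tert-butyl{[(1S)-1-(methylsulfanylmethoxy)cyclopent-2-en-1-yl]methoxy}diphenylsilane; 11 2-(phenylsulfanylmethyl)cyclopentane-1,3-dione
Product: 13 3-({[(1S)-1-{[tert-butyl(diphenyl)silyl]oxymethyl}cyclopent-2-en-1-yl]oxy}methoxy)-2-(phenylsulfanylmethyl)cyclopent-2-en-1-one, via chloromethyl ether 12 (not isolated)
Conditions: SO2Cl2 (1.0 equiv), cyclohexene, CH2Cl2, −78 → 0 °C; volatiles removed; then 11, i-Pr2NEt, CH2Cl2, 0 °C → rt
Reagents that add atoms: none
Why: SO2Cl2 cleaves the O,S-acetal to the chloromethyl ether (cyclohexene scavenges MeSCl), and this hard α-chloro ether alkylates the dione enolate at oxygen. The dione is symmetric, so only one vinylogous ester can form.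

Step 8
Reactants: 13 3-({[(1S)-1-{[tert-butyl(diphenyl)silyl]oxymethyl}cyclopent-2-en-1-yl]oxy}methoxy)-2-(phenylsulfanylmethyl)cyclopent-2-en-1-one
Product: 16 (1α-H,5α-H)-15-(tert-butyldiphenylsilyloxy)-4β-hydroxy-14-(phenylsulfanyl)-11,12,13-trinorguaiane-6,9-dione, via cyclobutane photoadduct 14 (not isolated), via cyclobutanol 15 (not isolated)
Conditions: hν (Pyrex-filtered medium-pressure Hg lamp, λ > 300 nm), degassed MeCN (0.01 mol/L), 0 °C; then aq. HCl (2 mol/L), THF, 0 °C → rt
Reagents that add atoms: none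
Why: This is an intramolecular de Mayo reaction (enone–alkene [2+2] photocycloaddition of a 1,3-dione enol derivative, then retro-aldol ring expansion), here with the partners joined through a formaldehyde acetal. The triplet 3-alkoxyenone adds through its β-carbon C6 to C5 of the cyclopentene in a 6-exo closure that forms the 1,3-dioxane ring (C6, O, CH2, O, C4, C5), and the 1,4-biradical collapses by C10–C1 bonding to the cis-fused cyclobutane 14. A six-membered ring can only be fused cis to the cyclopentane, so the C5–C6 bond goes to the alkene face bearing the C4 oxygen and the cyclobutane closure puts C1–C10 on the same face; both new centres C1 and C5 are thus set by the Sharpless-derived centre C4, while C10 is quaternary in 14 and an epimerizable methine in 16. The four-atom tether also secures the regiochemistry (C6 to C5 and C10 to C1, not the crossed mode), and light above 300 nm excites only the enone. Aqueous acid then cleaves the acetal with loss of formaldehyde, and the freed cyclobutanol 15, β to the C9 ketone, opens by retro-aldol cleavage of the strained C6–C10 bond; this is a ring expansion, not a cyclization, and leaves C6 and C9 as the carbonyl groups of the new seven-membered ring. The acid treatment is kept short and cold because 16 is itself a β-hydroxy ketone (C4 hydroxyl, C6 carbonyl) that could dehydrate or undergo a second retro-aldol opening.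

Step 9
Reactants: 16 (1α-H,5α-H)-15-(tert-butyldiphenylsilyloxy)-4β-hydroxy-14-(phenylsulfanyl)-11,12,13-trinorguaiane-6,9-dione
Product: 17 (1α-H,5α-H)-15-(tert-butyldiphenylsilyloxy)-4β-hydroxy-14-(phenylsulfinyl)-11,12,13-trinorguaiane-6,9-dione
Conditions: mCPBA (1.0 equiv), NaHCO3, CH2Cl2, −78 °C
Reagents that add atoms: 3-chloroperoxybenzoic acid, OOC(=O)c1cccc(Cl)c1
Why: Sulfide-to-sulfoxide oxidation is far faster than Baeyer–Villiger oxidation of the ketones at −78 °C with one equivalent of peracid.

Step 10
Reactants: 17 (1α-H,5α-H)-15-(tert-butyldiphenylsilyloxy)-4β-hydroxy-14-(phenylsulfinyl)-11,12,13-trinorguaiane-6,9-dione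
Product: 18 (1α-H,5α-H)-15-(tert-butyldiphenylsilyloxy)-4β,14-epoxy-14-(phenylsulfanyl)-11,12,13-trinorguaiane-6,9-dione
Conditions: (CF3CO)2O, 2,6-lutidine, CH2Cl2, −78 → 0 °C
Reagents that add atoms: none
Why: Pummerer reaction: O-acylation of the sulfoxide and loss of a C14 proton give a thionium ion, which the C4 hydroxyl captures in a six-membered closure; this is possible only because C10 and O4 lie on the same face of the cyclopentane. Etherifying O4 also removes the retro-aldol liability of the β-hydroxy ketone.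

Step 11
Reactants: 18 (1α-H,5α-H)-15-(tert-butyldiphenylsilyloxy)-4β,14-epoxy-14-(phenylsulfanyl)-11,12,13-trinorguaiane-6,9-dione
Product: 20 (1α-H,5α-H)-15-(tert-butyldiphenylsilyloxy)-4β,14-epoxy-11,12,13-trinorguai-10(14)-ene-6,9-dione, via sulfoxide 19 (not isolated)
Conditions: mCPBA (1.0 equiv), NaHCO3, CH2Cl2, −78 °C; then toluene, 60 °C
Reagents that add atoms: none
Why: Oxidation of the O,S-acetal sulfur and syn-elimination of benzenesulfenic acid across C14–C10 (the C10 hydrogen is activated by the C9 carbonyl) give the vinylogous ester under neutral conditions. Amine bases are avoided because enolization of the C6 ketone toward C5 would expel O4 by β-elimination.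

Step 12
Reactants: 20 (1α-H,5α-H)-15-(tert-butyldiphenylsilyloxy)-4β,14-epoxy-11,12,13-trinorguai-10(14)-ene-6,9-dione
Product: 22 tert-butyl (1α-H,5α-H)-15-(tert-butyldiphenylsilyloxy)-4β,14-epoxy-6,9-dioxo-13-norguaia-7(11),10(14)-dien-12-oate, via aldol adduct 21 (not isolated)
Conditions: LiN(SiMe3)2 (1.05 equiv), THF, −78 °C; tert-butyl glyoxylate; then MsCl, Et3N, −78 → 0 °C
Reagents that add atoms: tert-butyl glyoxylate, O=CC(=O)OC(C)(C)C
Why: Aldol condensation: kinetic deprotonation of the C6 ketone at the methylene C7, addition to the glyoxylate and elimination of the mesylate give the alkylidene keto ester. C7 is expected to be more acidic than C8 (α′ to the vinylogous ester carbonyl) and more accessible than the bridging methine C5.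

Step 13
Reactants: 22 tert-butyl (1α-H,5α-H)-15-(tert-butyldiphenylsilyloxy)-4β,14-epoxy-6,9-dioxo-13-norguaia-7(11),10(14)-dien-12-oate
Product: 23 tert-butyl (1α-H,5α-H,7α-H)-15-(tert-butyldiphenylsilyloxy)-4β,14-epoxy-6,9-dioxo-13-(phenylsulfanyl)guai-10(14)-en-12-oate
Conditions: Li[Cu(CH2SPh)2] (from PhSMe, n-BuLi, DABCO; CuI), THF, −78 °C; AcOH quench at −78 °C
Reagents that add atoms: thioanisole (as its lithium cuprate), CSc1ccccc1
Why: Organocuprate conjugate addition to the doubly activated alkene occurs at C11 (β to the ketone, α to the ester) and brings in C13 as a masked methylene. The C6 enolate is then protonated at C7 from the α face, opposite the O4–C14 bridge, which puts the side chain β.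

Step 14
Reactants: 23 tert-butyl (1α-H,5α-H,7α-H)-15-(tert-butyldiphenylsilyloxy)-4β,14-epoxy-6,9-dioxo-13-(phenylsulfanyl)guai-10(14)-en-12-oate
Product: 24 tert-butyl (1α-H,5α-H,7α-H)-15-(tert-butyldiphenylsilyloxy)-4β,14-epoxy-6β-hydroxy-9-oxo-13-(phenylsulfanyl)guai-10(14)-en-12-oate
Conditions: NaBH4, MeOH/THF, −40 °C
Reagents that add atoms: none
Why: Hydride should attack the C6 ketone from the α face, because the β face is covered by the O4–C14 bridge, the quaternary C4 and the β side chain on C7; this gives the 6β-alcohol. The isolated ketone is more electrophilic than the C9 vinylogous ester carbonyl, and the tert-butyl ester prevents closure to the cis-lactone.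

Step 15
Reactants: 24 tert-butyl (1α-H,5α-H,7α-H)-15-(tert-butyldiphenylsilyloxy)-4β,14-epoxy-6β-hydroxy-9-oxo-13-(phenylsulfanyl)guai-10(14)-en-12-oate
Product: 25 tert-butyl (1α-H,5α-H,7α-H)-15-(tert-butyldiphenylsilyloxy)-4β,14-epoxy-6β-(methylsulfonyloxy)-9-oxo-13-(phenylsulfanyl)guai-10(14)-en-12-oate
Conditions: MsCl, Et3N, CH2Cl2, 0 °C
Reagents that add atoms: methanesulfonyl chloride, CS(Cl)(=O)=O
Why: Sulfonylation through sulfene tolerates the hindered, concave 6β-hydroxyl and turns it into a leaving group with retention.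

Step 16
Reactants: 25 tert-butyl (1α-H,5α-H,7α-H)-15-(tert-butyldiphenylsilyloxy)-4β,14-epoxy-6β-(methylsulfonyloxy)-9-oxo-13-(phenylsulfanyl)guai-10(14)-en-12-oate
Product: 27 (1α-H,5α-H,7α-H)-15-(tert-butyldiphenylsilyloxy)-4β,14-epoxy-9-oxo-13-(phenylsulfanyl)guai-10(14)-en-6α,12-olide, via mesyloxy acid 26 (not isolated)
Conditions: CF3CO2H, CH2Cl2, 0 °C → rt; evaporate; then Cs2CO3, DMF, 40 °C
Reagents that add atoms: none
Why: Acidolysis of the tert-butyl ester and intramolecular SN2 displacement of the mesylate by the cesium carboxylate (5-exo-tet) invert C6. The lactone oxygen therefore ends on the α face and the lactone is trans-fused.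

Step 17
Reactants: 27 (1α-H,5α-H,7α-H)-15-(tert-butyldiphenylsilyloxy)-4β,14-epoxy-9-oxo-13-(phenylsulfanyl)guai-10(14)-en-6α,12-olide
Product: 29 (1α-H,5α-H,7α-H)-15-(tert-butyldiphenylsilyloxy)-4β,14-epoxy-9-oxoguaia-10(14),11(13)-dien-6α,12-olide, via sulfoxide 28 (not isolated)
Conditions: mCPBA (1.0 equiv), CH2Cl2, −78 °C; then toluene, CaCO3, 110 °C
Reagents that add atoms: none
Why: Sulfoxide formation and thermal syn-elimination, which can only involve the C11 hydrogen, unveil the α-methylene lactone without lactone enolate chemistry next to the more acidic C9 ketone.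

Step 18
Reactants: 29 (1α-H,5α-H,7α-H)-15-(tert-butyldiphenylsilyloxy)-4β,14-epoxy-9-oxoguaia-10(14),11(13)-dien-6α,12-olide
Product: 30 (1α-H,5α-H,7α-H)-15-(tert-butyldiphenylsilyloxy)-4β,14-epoxy-8α-hydroxy-9-oxoguaia-10(14),11(13)-dien-6α,12-olide
Conditions: KN(SiMe3)2 (1.1 equiv), THF, −78 °C; 2-(phenylsulfonyl)-3-phenyloxaziridine
Reagents that add atoms: 2-(phenylsulfonyl)-3-phenyloxaziridine, O=S(=O)(c1ccccc1)N1OC1c1ccccc1
Why: α′-Deprotonation of the vinylogous ester at C8 (the only acidic site left) and oxidation of the enolate by the Davis oxaziridine should occur on the α face, anti to the β-oriented C7–C11 bond and to the bridge, giving the 8α-alcohol.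

Step 19
Reactants: 30 (1α-H,5α-H,7α-H)-15-(tert-butyldiphenylsilyloxy)-4β,14-epoxy-8α-hydroxy-9-oxoguaia-10(14),11(13)-dien-6α,12-olide
Product: 32 (1α-H,5α-H,7α-H)-15-(tert-butyldiphenylsilyloxy)-4β,14-epoxy-8β-hydroxy-9-oxoguaia-10(14),11(13)-dien-6α,12-olide, via formate 31 (not isolated)
Conditions: HCO2H, PPh3, DIAD, THF, 0 °C → rt; then NaHCO3, MeOH, 0 °C
Reagents that add atoms: formic acid, OC=O
Why: Mitsunobu reaction with a small, acidic pronucleophile inverts the α-keto carbinol; SN2 is accelerated next to a carbonyl and the neighbouring H-7 is syn, so elimination is disfavoured. Mild methanolysis of the labile formate then gives the 8β-alcohol, cis to C11.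

Step 20
Reactants: 32 (1α-H,5α-H,7α-H)-15-(tert-butyldiphenylsilyloxy)-4β,14-epoxy-8β-hydroxy-9-oxoguaia-10(14),11(13)-dien-6α,12-olide
Product: 33 (1α-H,5α-H,7α-H)-15-(tert-butyldiphenylsilyloxy)-4β,14-epoxy-8β,9α-dihydroxyguaia-10(14),11(13)-dien-6α,12-olide
Conditions: Me4NBH(OAc)3, AcOH/MeCN, −30 → 0 °C
Reagents that add atoms: none
Why: Hydroxyl-directed reduction of the Evans–Saksena type: the 8β-oxygen binds boron and delivers hydride intramolecularly to C9 on the β face, giving the trans (8β,9α) diol. An external hydride would be expected to attack anti to the C8 oxygen and give the 9-epimer, and the α-methylene lactone is inert to this reagent.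

Step 21
Reactants: 33 (1α-H,5α-H,7α-H)-15-(tert-butyldiphenylsilyloxy)-4β,14-epoxy-8β,9α-dihydroxyguaia-10(14),11(13)-dien-6α,12-olide
Product: 34 (1α-H,5α-H,7α-H)-9α-acetoxy-15-(tert-butyldiphenylsilyloxy)-4β,14-epoxy-8β-hydroxyguaia-10(14),11(13)-dien-6α,12-olide
Conditions: AcCl (1.05 equiv), 2,4,6-collidine, CH2Cl2, −78 °C
Reagents that add atoms: acetyl chloride, CC(Cl)=O
Why: The allylic 9α-hydroxyl is flanked by the sp2 carbon C10, whereas the 8β-hydroxyl is cis to the lactone carbon C11 on the concave face. A limiting amount of acetyl chloride with a weak hindered base at low temperature should therefore acetylate O9 selectively.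

Step 22
Reactants: 34 (1α-H,5α-H,7α-H)-9α-acetoxy-15-(tert-butyldiphenylsilyloxy)-4β,14-epoxy-8β-hydroxyguaia-10(14),11(13)-dien-6α,12-olide; 35 (R)-2-methylbutanoic acid
Product: 36 (1α-H,5α-H,7α-H)-9α-acetoxy-15-(tert-butyldiphenylsilyloxy)-4β,14-epoxy-8β-[(2R)-2-methylbutanoyloxy]guaia-10(14),11(13)-dien-6α,12-olide
Conditions: N,N'-diisopropylcarbodiimide, DMAP (cat.), CH2Cl2, 0 °C → rt
Reagents that add atoms: none
Why: Carbodiimide esterification with catalytic DMAP acylates the remaining hindered 8β-hydroxyl; an α-alkyl acid without an α-heteroatom is expected to keep its configuration under these conditions.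

Step 23
Reactants: 36 (1α-H,5α-H,7α-H)-9α-acetoxy-15-(tert-butyldiphenylsilyloxy)-4β,14-epoxy-8β-[(2R)-2-methylbutanoyloxy]guaia-10(14),11(13)-dien-6α,12-olide
Product: 37 (1α-H,5α-H,7α-H)-9α-acetoxy-4β,14-epoxy-15-hydroxy-8β-[(2R)-2-methylbutanoyloxy]guaia-10(14),11(13)-dien-6α,12-olide (CNP0013863.3)
Conditions: Bu4NF, AcOH (1:1), THF, 0 °C → rt
Reagents that add atoms: none
Why: Fluoride buffered with acetic acid removes the silyl ether without base-induced acyl migration, conjugate addition to the α-methylene lactone or acid-induced ionization of the allylic acetate.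

## Compound list

1 | methyl cyclopent-1-ene-1-carboxylate | COC(=O)C1=CCCC1 | starting material
2 | cyclopent-1-en-1-ylmethanol | OCC1=CCCC1 | intermediate
3 | [(1R,5R)-6-oxabicyclo[3.1.0]hexan-1-yl]methanol | O1[C@@]2(CO)CCC[C@@H]12 | intermediate
4 | tert-butyl{[(1R,5R)-6-oxabicyclo[3.1.0]hexan-1-yl]methoxy}diphenylsilane | O1[C@@]2(CO[Si](c3ccccc3)(c3ccccc3)C(C)(C)C)CCC[C@@H]12 | intermediate
5 | (1R,2S)-1-[(tert-butyldiphenylsilyloxy)methyl]-2-(phenylselanyl)cyclopentan-1-ol | O[C@@]1(CO[Si](c2ccccc2)(c2ccccc2)C(C)(C)C)CCC[C@@H]1[Se]c1ccccc1 | intermediate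
6 | (1R,2S)-1-[(tert-butyldiphenylsilyloxy)methyl]-2-(phenylseleninyl)cyclopentan-1-ol | O[C@@]1(CO[Si](c2ccccc2)(c2ccccc2)C(C)(C)C)CCC[C@@H]1[Se](=O)c1ccccc1 | intermediate
7 | (1S)-1-[(tert-butyldiphenylsilyloxy)methyl]cyclopent-2-en-1-ol | O[C@@]1(CO[Si](c2ccccc2)(c2ccccc2)C(C)(C)C)CCC=C1 | intermediate
8 | tert-butyl{[(1S)-1-(methylsulfanylmethoxy)cyclopent-2-en-1-yl]methoxy}diphenylsilane | CSCO[C@@]1(CO[Si](c2ccccc2)(c2ccccc2)C(C)(C)C)CCC=C1 | intermediate
9 | cyclopentane-1,3-dione | O=C1CCC(=O)C1 | starting material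
10 | thiophenol | Sc1ccccc1 | starting material
11 | 2-(phenylsulfanylmethyl)cyclopentane-1,3-dione (drawn as the diketone; enolized in solution) | O=C1CCC(=O)C1CSc1ccccc1 | intermediate
12 | tert-butyl{[(1S)-1-(chloromethoxy)cyclopent-2-en-1-yl]methoxy}diphenylsilane | ClCO[C@@]1(CO[Si](c2ccccc2)(c2ccccc2)C(C)(C)C)CCC=C1 | intermediate
13 | 3-({[(1S)-1-{[tert-butyl(diphenyl)silyl]oxymethyl}cyclopent-2-en-1-yl]oxy}methoxy)-2-(phenylsulfanylmethyl)cyclopent-2-en-1-one | O=C1CCC(OCO[C@@]2(CO[Si](c3ccccc3)(c3ccccc3)C(C)(C)C)CCC=C2)=C1CSc1ccccc1 | intermediate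
14 | acetal-bridged cyclobutane photoadduct (bonds C5–C6 and C1–C10 formed, O6–CH2–O4 dioxane retained, cis-anti-cis) | O=C1CC[C@@]2(OCO[C@@]3(CO[Si](c5ccccc5)(c5ccccc5)C(C)(C)C)CC[C@@H]4[C@@H]23)[C@@]14CSc1ccccc1 | intermediate
15 | cyclobutanol after acetal cleavage (6-hydroxy cyclobutane, free 4β-hydroxyl) | O=C1CC[C@@]2(O)[C@]1(CSc3ccccc3)[C@@H]1CC[C@@](O)(CO[Si](c3ccccc3)(c3ccccc3)C(C)(C)C)[C@@H]12 | intermediate
16 | (1α-H,5α-H)-15-(tert-butyldiphenylsilyloxy)-4β-hydroxy-14-(phenylsulfanyl)-11,12,13-trinorguaiane-6,9-dione | O=C1CCC(=O)C(CSc2ccccc2)[C@@H]2CC[C@@](O)(CO[Si](c3ccccc3)(c3ccccc3)C(C)(C)C)[C@H]12 | intermediate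
17 | (1α-H,5α-H)-15-(tert-butyldiphenylsilyloxy)-4β-hydroxy-14-(phenylsulfinyl)-11,12,13-trinorguaiane-6,9-dione | O=C1CCC(=O)C(CS(=O)c2ccccc2)[C@@H]2CC[C@@](O)(CO[Si](c3ccccc3)(c3ccccc3)C(C)(C)C)[C@H]12 | intermediate
18 | (1α-H,5α-H)-15-(tert-butyldiphenylsilyloxy)-4β,14-epoxy-14-(phenylsulfanyl)-11,12,13-trinorguaiane-6,9-dione | O=C2CCC(=O)C1C(Sc4ccccc4)O[C@@]3(CO[Si](c4ccccc4)(c4ccccc4)C(C)(C)C)CC[C@@H]1[C@@H]23 | intermediate
19 | (1α-H,5α-H)-15-(tert-butyldiphenylsilyloxy)-4β,14-epoxy-14-(phenylsulfinyl)-11,12,13-trinorguaiane-6,9-dione | O=C2CCC(=O)C1C(S(=O)c4ccccc4)O[C@@]3(CO[Si](c4ccccc4)(c4ccccc4)C(C)(C)C)CC[C@@H]1[C@@H]23 | intermediate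
20 | (1α-H,5α-H)-15-(tert-butyldiphenylsilyloxy)-4β,14-epoxy-11,12,13-trinorguai-10(14)-ene-6,9-dione | O=C2CCC(=O)C1=CO[C@@]3(CO[Si](c4ccccc4)(c4ccccc4)C(C)(C)C)CC[C@@H]1[C@@H]23 | intermediate
21 | tert-butyl (1α-H,5α-H)-15-(tert-butyldiphenylsilyloxy)-4β,14-epoxy-11-hydroxy-6,9-dioxo-13-norguai-10(14)-en-12-oate | O=C2C(C(O)C(=O)OC(C)(C)C)CC(=O)C1=CO[C@@]3(CO[Si](c4ccccc4)(c4ccccc4)C(C)(C)C)CC[C@@H]1[C@@H]23 | intermediate
22 | tert-butyl (1α-H,5α-H)-15-(tert-butyldiphenylsilyloxy)-4β,14-epoxy-6,9-dioxo-13-norguaia-7(11),10(14)-dien-12-oate | O=C2C(=CC(=O)OC(C)(C)C)CC(=O)C1=CO[C@@]3(CO[Si](c4ccccc4)(c4ccccc4)C(C)(C)C)CC[C@@H]1[C@@H]23 | intermediate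
23 | tert-butyl (1α-H,5α-H,7α-H)-15-(tert-butyldiphenylsilyloxy)-4β,14-epoxy-6,9-dioxo-13-(phenylsulfanyl)guai-10(14)-en-12-oate | O=C2[C@H](C(CSc4ccccc4)C(=O)OC(C)(C)C)CC(=O)C1=CO[C@@]3(CO[Si](c4ccccc4)(c4ccccc4)C(C)(C)C)CC[C@@H]1[C@@H]23 | intermediate
24 | tert-butyl (1α-H,5α-H,7α-H)-15-(tert-butyldiphenylsilyloxy)-4β,14-epoxy-6β-hydroxy-9-oxo-13-(phenylsulfanyl)guai-10(14)-en-12-oate | O[C@@H]2[C@H](C(CSc4ccccc4)C(=O)OC(C)(C)C)CC(=O)C1=CO[C@@]3(CO[Si](c4ccccc4)(c4ccccc4)C(C)(C)C)CC[C@@H]1[C@@H]23 | intermediate
25 | tert-butyl (1α-H,5α-H,7α-H)-15-(tert-butyldiphenylsilyloxy)-4β,14-epoxy-6β-(methylsulfonyloxy)-9-oxo-13-(phenylsulfanyl)guai-10(14)-en-12-oate | CS(=O)(=O)O[C@@H]2[C@H](C(CSc4ccccc4)C(=O)OC(C)(C)C)CC(=O)C1=CO[C@@]3(CO[Si](c4ccccc4)(c4ccccc4)C(C)(C)C)CC[C@@H]1[C@@H]23 | intermediate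
26 | (1α-H,5α-H,7α-H)-15-(tert-butyldiphenylsilyloxy)-4β,14-epoxy-6β-(methylsulfonyloxy)-9-oxo-13-(phenylsulfanyl)guai-10(14)-en-12-oic acid | CS(=O)(=O)O[C@@H]2[C@H](C(CSc4ccccc4)C(=O)O)CC(=O)C1=CO[C@@]3(CO[Si](c4ccccc4)(c4ccccc4)C(C)(C)C)CC[C@@H]1[C@@H]23 | intermediate
27 | (1α-H,5α-H,7α-H)-15-(tert-butyldiphenylsilyloxy)-4β,14-epoxy-9-oxo-13-(phenylsulfanyl)guai-10(14)-en-6α,12-olide | C1(CSc4ccccc4)C(=O)O[C@H]2[C@H]1CC(=O)C1=CO[C@@]3(CO[Si](c4ccccc4)(c4ccccc4)C(C)(C)C)CC[C@@H]1[C@@H]23 | intermediate
28 | (1α-H,5α-H,7α-H)-15-(tert-butyldiphenylsilyloxy)-4β,14-epoxy-9-oxo-13-(phenylsulfinyl)guai-10(14)-en-6α,12-olide | C1(CS(=O)c4ccccc4)C(=O)O[C@H]2[C@H]1CC(=O)C1=CO[C@@]3(CO[Si](c4ccccc4)(c4ccccc4)C(C)(C)C)CC[C@@H]1[C@@H]23 | intermediate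
29 | (1α-H,5α-H,7α-H)-15-(tert-butyldiphenylsilyloxy)-4β,14-epoxy-9-oxoguaia-10(14),11(13)-dien-6α,12-olide | C=C1C(=O)O[C@H]2[C@H]1CC(=O)C1=CO[C@@]3(CO[Si](c4ccccc4)(c4ccccc4)C(C)(C)C)CC[C@@H]1[C@@H]23 | intermediate
30 | (1α-H,5α-H,7α-H)-15-(tert-butyldiphenylsilyloxy)-4β,14-epoxy-8α-hydroxy-9-oxoguaia-10(14),11(13)-dien-6α,12-olide | C=C1C(=O)O[C@H]2[C@H]1[C@@H](O)C(=O)C1=CO[C@@]3(CO[Si](c4ccccc4)(c4ccccc4)C(C)(C)C)CC[C@@H]1[C@@H]23 | intermediate
31 | (1α-H,5α-H,7α-H)-15-(tert-butyldiphenylsilyloxy)-4β,14-epoxy-8β-(formyloxy)-9-oxoguaia-10(14),11(13)-dien-6α,12-olide | C=C1C(=O)O[C@H]2[C@H]1[C@H](OC=O)C(=O)C1=CO[C@@]3(CO[Si](c4ccccc4)(c4ccccc4)C(C)(C)C)CC[C@@H]1[C@@H]23 | intermediate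
32 | (1α-H,5α-H,7α-H)-15-(tert-butyldiphenylsilyloxy)-4β,14-epoxy-8β-hydroxy-9-oxoguaia-10(14),11(13)-dien-6α,12-olide | C=C1C(=O)O[C@H]2[C@H]1[C@H](O)C(=O)C1=CO[C@@]3(CO[Si](c4ccccc4)(c4ccccc4)C(C)(C)C)CC[C@@H]1[C@@H]23 | intermediate
33 | (1α-H,5α-H,7α-H)-15-(tert-butyldiphenylsilyloxy)-4β,14-epoxy-8β,9α-dihydroxyguaia-10(14),11(13)-dien-6α,12-olide | C=C1C(=O)O[C@H]2[C@H]1[C@H](O)[C@@H](O)C1=CO[C@@]3(CO[Si](c4ccccc4)(c4ccccc4)C(C)(C)C)CC[C@@H]1[C@@H]23 | intermediate
34 | (1α-H,5α-H,7α-H)-9α-acetoxy-15-(tert-butyldiphenylsilyloxy)-4β,14-epoxy-8β-hydroxyguaia-10(14),11(13)-dien-6α,12-olide | C=C1C(=O)O[C@H]2[C@H]1[C@H](O)[C@@H](OC(C)=O)C1=CO[C@@]3(CO[Si](c4ccccc4)(c4ccccc4)C(C)(C)C)CC[C@@H]1[C@@H]23 | intermediate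
35 | (R)-2-methylbutanoic acid | CC[C@@H](C)C(=O)O | starting material
36 | (1α-H,5α-H,7α-H)-9α-acetoxy-15-(tert-butyldiphenylsilyloxy)-4β,14-epoxy-8β-[(2R)-2-methylbutanoyloxy]guaia-10(14),11(13)-dien-6α,12-olide | C=C1C(=O)O[C@H]2[C@H]1[C@H](OC(=O)[C@H](C)CC)[C@@H](OC(C)=O)C1=CO[C@@]3(CO[Si](c4ccccc4)(c4ccccc4)C(C)(C)C)CC[C@@H]1[C@@H]23 | intermediate
37 | (1α-H,5α-H,7α-H)-9α-acetoxy-4β,14-epoxy-15-hydroxy-8β-[(2R)-2-methylbutanoyloxy]guaia-10(14),11(13)-dien-6α,12-olide (CNP0013863.3) | C=C1C(=O)O[C@H]2[C@H]1[C@H](OC(=O)[C@H](C)CC)[C@@H](OC(C)=O)C1=CO[C@@]3(CO)CC[C@@H]1[C@@H]23 | target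

## Step count and least certain steps

Total step count: 23. Longest linear sequence: 22 steps (steps 1–5 and 7–23; step 6 is the one-step side branch).

**Step 8 (key step).** The aryl sulfide may quench the enone triplet by electron transfer, or the allylic carbon–sulfur bond may be cleaved photochemically, so that cycloaddition is slow or the C14 carrier is lost. In the acid phase, the formaldehyde acetal may hydrolyse slowly, and the β-hydroxy ketone that is formed may dehydrate or open by retro-aldol cleavage. Fallback: C14 is carried as a photostable sulfone. The route sets out from 9, which is condensed with formaldehyde and PhSO2Na (AcOH/H2O) to give 2-(phenylsulfonylmethyl)cyclopentane-1,3-dione F1. F1 is alkylated at oxygen with chloromethyl ether 12 to the sulfonyl analogue of the precursor F2, and irradiation followed by aqueous acid gives the sulfonyl dione F3. Treating F3 with thiophenol and Et3N exchanges sulfinate for thiolate by elimination–addition in one flask and returns to 16.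

**Step 10.** The activated sulfoxide may lose sulfur by β-elimination through the acidic C10 hydrogen instead of forming the thionium ion, or the tertiary alcohol may be trifluoroacetylated before it can capture the thionium ion. Fallback: the elimination is made the intended reaction. Sulfoxide 17 is warmed in toluene to give the 10-methylene dione F4. Oxidative alkoxylation with PdCl2(MeCN)2 (catalytic) and benzoquinone (alkoxypalladation by the C4 hydroxyl at C14, then β-hydride elimination) closes the ring directly to the vinylogous ester 20, bypassing 18 and 19.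

**Step 12.** The base may deprotonate C8 instead of C7, giving the regioisomeric aldol, or C5, which opens the O4 bridge by β-elimination. Fallback: the two carbonyl groups are told apart by electrophilicity, not acidity. Compound 20 is condensed with pyrrolidine (molecular sieves) at the more electrophilic C6 ketone to give the less substituted enamine F5. F5 is then allowed to react with tert-butyl glyoxylate, and hydrolysis with dehydration gives 22.

**Step 14.** Hydride may enter from the unexpected face, or the C9 carbonyl may be reduced as well. Fallback: if reduction of 23 gives the 6α-hydroxy ester F6, the inversion is not needed. F6 is treated with CF3CO2H, which removes the tert-butyl group and lactonizes with retention to 27 directly, so steps 15 and 16 drop out. An over-reduced allylic C9 alcohol would be reoxidized with MnO2.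

**Step 19.** The activated α-keto carbinol may enolize (epimerization or no substitution), or the nucleophile may approach the β face too slowly. Fallback: inversion by oxidation and reduction. Alcohol 30 is oxidized with buffered Dess–Martin periodinane to the 8,9-dione F7, which is reduced at once with NaBH4 at −78 °C. Hydride enters the more electrophilic C8 carbonyl from the open α face and gives 32 (or, by internal delivery, 33). The dione must not be stored because it can enolize toward C7.

**Step 21.** Regioselectivity between the two hydroxyl groups may be poor, or the acetate may migrate from O9 to O8 during the next acylation. Fallback: a protecting-group detour from 33. The 9-hydroxyl is silylated selectively with the bulkier Et3SiCl (imidazole, −40 °C) to the 9-O-triethylsilyl ether F8. O8 is esterified with 35 to F9, the triethylsilyl group is removed with pyridine-buffered HF·pyridine to give the 9-alcohol F10, and acetylation (Ac2O, pyridine) returns to 36. If O8 proves the more reactive hydroxyl, the order of the two acylations of 33 is simply reversed.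

## Further compounds

F1 | step 8 | 2-(phenylsulfonylmethyl)cyclopentane-1,3-dione | O=C1CCC(=O)C1CS(=O)(=O)c1ccccc1
F2 | step 8 | 3-({[(1S)-1-{[tert-butyl(diphenyl)silyl]oxymethyl}cyclopent-2-en-1-yl]oxy}methoxy)-2-(phenylsulfonylmethyl)cyclopent-2-en-1-one | O=C1CCC(OCO[C@@]2(CO[Si](c3ccccc3)(c3ccccc3)C(C)(C)C)CCC=C2)=C1CS(=O)(=O)c1ccccc1
F3 | step 8 | (1α-H,5α-H)-15-(tert-butyldiphenylsilyloxy)-4β-hydroxy-14-(phenylsulfonyl)-11,12,13-trinorguaiane-6,9-dione | O=C1CCC(=O)C(CS(=O)(=O)c2ccccc2)[C@@H]2CC[C@@](O)(CO[Si](c3ccccc3)(c3ccccc3)C(C)(C)C)[C@H]12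
F4 | step 10 | (1α-H,5α-H)-15-(tert-butyldiphenylsilyloxy)-4β-hydroxy-11,12,13-trinorguai-10(14)-ene-6,9-dione | O=C1CCC(=O)C(=C)[C@@H]2CC[C@@](O)(CO[Si](c3ccccc3)(c3ccccc3)C(C)(C)C)[C@H]12
F5 | step 12 | pyrrolidine enamine of 20 at C6 (C6=C7) | C2(N4CCCC4)=CCC(=O)C1=CO[C@@]3(CO[Si](c5ccccc5)(c5ccccc5)C(C)(C)C)CC[C@@H]1[C@@H]23
F6 | step 14 | tert-butyl (1α-H,5α-H,7α-H)-15-(tert-butyldiphenylsilyloxy)-4β,14-epoxy-6α-hydroxy-9-oxo-13-(phenylsulfanyl)guai-10(14)-en-12-oate | O[C@H]2[C@H](C(CSc4ccccc4)C(=O)OC(C)(C)C)CC(=O)C1=CO[C@@]3(CO[Si](c4ccccc4)(c4ccccc4)C(C)(C)C)CC[C@@H]1[C@@H]23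
F7 | step 19 | (1α-H,5α-H,7α-H)-15-(tert-butyldiphenylsilyloxy)-4β,14-epoxy-8,9-dioxoguaia-10(14),11(13)-dien-6α,12-olide | C=C1C(=O)O[C@H]2[C@H]1C(=O)C(=O)C1=CO[C@@]3(CO[Si](c4ccccc4)(c4ccccc4)C(C)(C)C)CC[C@@H]1[C@@H]23
F8 | step 21 | (1α-H,5α-H,7α-H)-15-(tert-butyldiphenylsilyloxy)-4β,14-epoxy-8β-hydroxy-9α-(triethylsilyloxy)guaia-10(14),11(13)-dien-6α,12-olide | C=C1C(=O)O[C@H]2[C@H]1[C@H](O)[C@@H](O[Si](CC)(CC)CC)C1=CO[C@@]3(CO[Si](c4ccccc4)(c4ccccc4)C(C)(C)C)CC[C@@H]1[C@@H]23
F9 | step 21 | (1α-H,5α-H,7α-H)-15-(tert-butyldiphenylsilyloxy)-4β,14-epoxy-8β-[(2R)-2-methylbutanoyloxy]-9α-(triethylsilyloxy)guaia-10(14),11(13)-dien-6α,12-olide | C=C1C(=O)O[C@H]2[C@H]1[C@H](OC(=O)[C@H](C)CC)[C@@H](O[Si](CC)(CC)CC)C1=CO[C@@]3(CO[Si](c4ccccc4)(c4ccccc4)C(C)(C)C)CC[C@@H]1[C@@H]23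
F10 | step 21 | (1α-H,5α-H,7α-H)-15-(tert-butyldiphenylsilyloxy)-4β,14-epoxy-9α-hydroxy-8β-[(2R)-2-methylbutanoyloxy]guaia-10(14),11(13)-dien-6α,12-olide | C=C1C(=O)O[C@H]2[C@H]1[C@H](OC(=O)[C@H](C)CC)[C@@H](O)C1=CO[C@@]3(CO[Si](c4ccccc4)(c4ccccc4)C(C)(C)C)CC[C@@H]1[C@@H]23
A1 | alternative 1 | 4(15)-methylene guaian-6,12-olide with 8-O-TBS, 9-O-triethylsilyl and 14-O-(4-methoxybenzyl) groups (product of the gold cyclization) | C1C(=O)O[C@H]2[C@H]1[C@H](O[Si](C)(C)C(C)(C)C)[C@@H](O[Si](CC)(CC)CC)[C@@H](COCc3ccc(OC)cc3)[C@@H]1CCC(=C)[C@@H]12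
A2 | alternative 1 | cycloheptene enyne acid, substrate of the gold cyclization | OC(=O)C[C@@H]1[C@H](O[Si](C)(C)C(C)(C)C)[C@@H](O[Si](CC)(CC)CC)[C@@H](COCc2ccc(OC)cc2)[C@H](CCC#C)C=C1
A3 | alternative 2 | C15-O-tert-butyldimethylsilyl ether of the target (product of the transannular cycloaddition) | C=C1C(=O)O[C@H]2[C@H]1[C@H](OC(=O)[C@H](C)CC)[C@@H](OC(C)=O)C1=CO[C@@]3(CO[Si](C)(C)C(C)(C)C)CC[C@@H]1[C@@H]23
A4 | alternative 2 | 14-oxo germacra-1(10),4-dien-6,12-olide with both ring alkenes trans, substrate of the transannular cycloaddition | C=C1C(=O)O[C@H]2[C@H]1[C@H](OC(=O)[C@H](C)CC)[C@@H](OC(C)=O)/C(C=O)=C/CC/C(CO[Si](C)(C)C(C)(C)C)=C/2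
A5 | alternative 3 | isoxazoline-bridged hydroazulene (product of the nitrile oxide cycloaddition) | N1=C2[C@H](CC(=O)OC)[C@H](O[Si](C)(C)C(C)(C)C)[C@@H](O[Si](CC)(CC)CC)[C@@H](C(OC)OC)[C@@H]3CC[C@](CO[Si](c4ccccc4)(c4ccccc4)C(C)(C)C)(O1)[C@H]23
A6 | alternative 3 | aldoxime carrying the cyclopentene, substrate of the nitrile oxide cycloaddition | ON=C[C@H](CC(=O)OC)[C@H](O[Si](C)(C)C(C)(C)C)[C@@H](O[Si](CC)(CC)CC)[C@@H](C(OC)OC)[C@@H]1CCC(CO[Si](c2ccccc2)(c2ccccc2)C(C)(C)C)=C1
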